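**Retrosynthetic overview**
1. Target 19 ⇐ hexasilyl enone 18 ⇐ Mannich α-methylenation of the silyl-protected deoxybenzoin 16 ⇐ hexaphenol 15 ⇐ hexamethyl ether 14.
2. 14 ⇐ Friedel–Crafts acylation at C7 of the 3-aroyl-2-arylbenzofuran 12 with (4-methoxyphenyl)acetyl chloride 13.
3. 12 ⇐ aryl Grignard addition and oxidation on the 2-aryl-3-formylbenzofuran 8.
4. 8 ⇐ acid cyclisation of keto acetal 6 ⇐ oxidative 1,2-aryl shift of chalcone 5 ⇐ intermolecular Claisen–Schmidt aldol of aldehyde 2 with ketone 3. This aldol bond ends up as the C3–C(=O) bond of the target.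
5. Ring order: all four benzene rings are bought; the furan ring is the only ring formed (step 4).

Assumption: the target has no stereocentre, so "single enantiomer" needs no stereocontrol; the sp3 centres met on the way (4, 6, 7, 11, 17) are racemic and are all erased.

**Route**

Step 1
Reactants: 1 2-hydroxy-4,6-dimethoxybenzaldehyde
Product: 2 2,4-dimethoxy-6-(methoxymethoxy)benzaldehyde
Conditions: MOMCl, i-Pr2NEt, CH2Cl2, 0 °C → rt
Reagents that add atoms: chloromethyl methyl ether, COCCl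
Why: O-alkylation (MOM protection) of the one phenol that later becomes the furan oxygen; the acetal survives the base of step 2 and is removed by the acid of step 4.

Step 2
Reactants: 2 2,4-dimethoxy-6-(methoxymethoxy)benzaldehyde; 3 4'-methoxyacetophenone
Product: 5 (E)-3-[2,4-dimethoxy-6-(methoxymethoxy)phenyl]-1-(4-methoxyphenyl)prop-2-en-1-one, via β-hydroxy ketone 4 (not isolated)
Conditions: KOH, EtOH/H2O, rt, 24–48 h
Reagents that add atoms: none
Why: Claisen–Schmidt crossed aldol condensation: the aldehyde cannot enolise, the methyl ketone enolate adds to it, and E1cB dehydration gives only the conjugated E-alkene.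

Step 3
Reactants: 5 (E)-3-[2,4-dimethoxy-6-(methoxymethoxy)phenyl]-1-(4-methoxyphenyl)prop-2-en-1-one
Product: 6 2-[2,4-dimethoxy-6-(methoxymethoxy)phenyl]-3,3-dimethoxy-1-(4-methoxyphenyl)propan-1-one
Conditions: PhI(OH)OTs, MeOH, 0 °C → rt; NaHCO3 quench
Reagents that add atoms: methanol, CO
Why: Oxidative chalcone rearrangement by a trivalent iodine reagent: methoxy-iodination of the alkene, then a 1,2-shift of the electron-rich ring A aryl with loss of PhI and capture of the oxocarbenium by MeOH; the new centre is racemic and vanishes in step 4.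

Step 4
Reactants: 6 2-[2,4-dimethoxy-6-(methoxymethoxy)phenyl]-3,3-dimethoxy-1-(4-methoxyphenyl)propan-1-one
Product: 8 4,6-dimethoxy-2-(4-methoxyphenyl)-1-benzofuran-3-carbaldehyde, via cyclic acetal 7 (not isolated)
Conditions: TsOH·H2O, (CF3)2CHOH, rt
Reagents that add atoms: water, O
Why: Acid removes the MOM group and the phenol first closes on the acetal carbon (7); in the strongly ionising acidic medium the ring reopens and recloses on the aryl ketone, and cyclodehydration gives the 2-aryl-3-formylbenzofuran, so the 4-methoxyphenyl ends up on C2.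

Step 5
Reactants: 9 1-bromo-2,4-dimethoxybenzene
Product: 10 (2,4-dimethoxyphenyl)magnesium bromide
Conditions: Mg, I2 (cat.), THF, reflux; solution used directly
Reagents that add atoms: magnesium, [Mg]
Why: Grignard formation by insertion of magnesium into the aryl C–Br bond; the methoxy groups are inert.

Step 6
Reactants: 8 4,6-dimethoxy-2-(4-methoxyphenyl)-1-benzofuran-3-carbaldehyde; 10 (2,4-dimethoxyphenyl)magnesium bromide
Product: 11 (2,4-dimethoxyphenyl)[4,6-dimethoxy-2-(4-methoxyphenyl)-1-benzofuran-3-yl]methanol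
Conditions: THF, 0 °C → rt; aq. NH4Cl
Reagents that add atoms: none
Why: Grignard 1,2-addition to the only electrophile present, the aldehyde; the carbinol centre is racemic and is removed in step 7.

Step 7
Reactants: 11 (2,4-dimethoxyphenyl)[4,6-dimethoxy-2-(4-methoxyphenyl)-1-benzofuran-3-yl]methanol
Product: 12 (2,4-dimethoxyphenyl)[4,6-dimethoxy-2-(4-methoxyphenyl)-1-benzofuran-3-yl]methanone
Conditions: MnO2 (excess), CH2Cl2, rt
Reagents that add atoms: none
Why: Neutral MnO2 oxidation of a doubly benzylic alcohol, which avoids acid that would ionise this electron-rich carbinol.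

Step 8
Reactants: 12 (2,4-dimethoxyphenyl)[4,6-dimethoxy-2-(4-methoxyphenyl)-1-benzofuran-3-yl]methanone; 13 (4-methoxyphenyl)acetyl chloride
Product: 14 1-[3-(2,4-dimethoxybenzoyl)-4,6-dimethoxy-2-(4-methoxyphenyl)-1-benzofuran-7-yl]-2-(4-methoxyphenyl)ethan-1-one
Conditions: SnCl4 (2.5 equiv), CH2Cl2, 0 °C → rt
Reagents that add atoms: none
Why: Friedel–Crafts acylation: C7 of ring A has three oxygen donors (ortho OMe, ortho ring O, para OMe) and is less hindered than C5 between two OMe groups, while the other aryl rings are far less nucleophilic.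

Step 9
Reactants: 14 1-[3-(2,4-dimethoxybenzoyl)-4,6-dimethoxy-2-(4-methoxyphenyl)-1-benzofuran-7-yl]-2-(4-methoxyphenyl)ethan-1-one
Product: 15 1-[3-(2,4-dihydroxybenzoyl)-4,6-dihydroxy-2-(4-hydroxyphenyl)-1-benzofuran-7-yl]-2-(4-hydroxyphenyl)ethan-1-one
Conditions: BBr3 (15 equiv), CH2Cl2, −78 °C → rt; then MeOH/H2O
Reagents that add atoms: none
Why: Lewis-acid ether cleavage (bromide SN2 on the boron-activated methyl ethers) removes all six methyl groups while the benzofuran, both ketones and the still-saturated side chain tolerate BBr3.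

Step 10
Reactants: 15 1-[3-(2,4-dihydroxybenzoyl)-4,6-dihydroxy-2-(4-hydroxyphenyl)-1-benzofuran-7-yl]-2-(4-hydroxyphenyl)ethan-1-one
Product: 16 hexakis-O-(tert-butyldimethylsilyl) ether of 15
Conditions: TBSCl (9 equiv), imidazole, DMAP (cat.), DMF, rt → 40 °C
Reagents that add atoms: tert-butyldimethylsilyl chloride, CC(C)(C)[Si](C)(C)Cl
Why: Exhaustive phenol silylation masks the phenols against ring aminomethylation and against oxa-Michael addition of the C6 oxygen in step 11, and the groups come off later without strong acid or base.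

Step 11
Reactants: 16 hexakis-O-(tert-butyldimethylsilyl) ether of 15
Product: 18 hexakis-O-(tert-butyldimethylsilyl) ether of the target, via Mannich base 17 (not isolated)
Conditions: CH2(NMe2)2, Ac2O, DMF, rt → 50 °C
Reagents that add atoms: N,N,N',N'-tetramethylmethanediamine, CN(C)CN(C)C
Why: Mannich α-methylenation: the aminal and Ac2O give Me2N=CH2+, which aminomethylates the only enolisable position (the benzylic CH2), and N-acetylation of the Mannich base triggers E1cB loss of the amine to the 1,1-disubstituted enone.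

Step 12
Reactants: 18 hexakis-O-(tert-butyldimethylsilyl) ether of the target
Product: 19 1-[3-(2,4-dihydroxybenzoyl)-4,6-dihydroxy-2-(4-hydroxyphenyl)-1-benzofuran-7-yl]-2-(4-hydroxyphenyl)prop-2-en-1-one
Conditions: Et3N·3HF, THF, 0 °C → rt; work-up at pH 5–6, purification cold
Reagents that add atoms: none
Why: Fluoride-driven cleavage of the aryl silyl ethers in a weakly acidic medium, so no phenoxide forms that could add to the enone; no stereocentre is involved.

**Compound list**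
1 | 2-hydroxy-4,6-dimethoxybenzaldehyde | O=Cc1c(O)cc(OC)cc1OC | starting material
2 | 2,4-dimethoxy-6-(methoxymethoxy)benzaldehyde | O=Cc1c(OCOC)cc(OC)cc1OC | intermediate
3 | 4'-methoxyacetophenone | CC(=O)c1ccc(OC)cc1 | starting material
4 | 3-[2,4-dimethoxy-6-(methoxymethoxy)phenyl]-3-hydroxy-1-(4-methoxyphenyl)propan-1-one (racemic, not isolated) | COCOc1cc(OC)cc(OC)c1C(O)CC(=O)c1ccc(OC)cc1 | intermediate
5 | (E)-3-[2,4-dimethoxy-6-(methoxymethoxy)phenyl]-1-(4-methoxyphenyl)prop-2-en-1-one | COCOc1cc(OC)cc(OC)c1/C=C/C(=O)c1ccc(OC)cc1 | intermediate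
6 | 2-[2,4-dimethoxy-6-(methoxymethoxy)phenyl]-3,3-dimethoxy-1-(4-methoxyphenyl)propan-1-one (racemic) | COCOc1cc(OC)cc(OC)c1C(C(OC)OC)C(=O)c1ccc(OC)cc1 | intermediate
7 | (2,4,6-trimethoxy-2,3-dihydro-1-benzofuran-3-yl)(4-methoxyphenyl)methanone (diastereomer mixture, not isolated) | COC1Oc2cc(OC)cc(OC)c2C1C(=O)c1ccc(OC)cc1 | intermediate
8 | 4,6-dimethoxy-2-(4-methoxyphenyl)-1-benzofuran-3-carbaldehyde | O=Cc1c(-c2ccc(OC)cc2)oc2cc(OC)cc(OC)c12 | intermediate
9 | 1-bromo-2,4-dimethoxybenzene | COc1ccc(Br)c(OC)c1 | starting material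
10 | (2,4-dimethoxyphenyl)magnesium bromide | COc1ccc([Mg]Br)c(OC)c1 | intermediate
11 | (2,4-dimethoxyphenyl)[4,6-dimethoxy-2-(4-methoxyphenyl)-1-benzofuran-3-yl]methanol (racemic) | COc1ccc(C(O)c2c(-c3ccc(OC)cc3)oc3cc(OC)cc(OC)c23)c(OC)c1 | intermediate
12 | (2,4-dimethoxyphenyl)[4,6-dimethoxy-2-(4-methoxyphenyl)-1-benzofuran-3-yl]methanone | COc1ccc(C(=O)c2c(-c3ccc(OC)cc3)oc3cc(OC)cc(OC)c23)c(OC)c1 | intermediate
13 | (4-methoxyphenyl)acetyl chloride | COc1ccc(CC(=O)Cl)cc1 | starting material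
14 | 1-[3-(2,4-dimethoxybenzoyl)-4,6-dimethoxy-2-(4-methoxyphenyl)-1-benzofuran-7-yl]-2-(4-methoxyphenyl)ethan-1-one | COc1ccc(CC(=O)c2c(OC)cc(OC)c3c(C(=O)c4ccc(OC)cc4OC)c(-c4ccc(OC)cc4)oc23)cc1 | intermediate
15 | 1-[3-(2,4-dihydroxybenzoyl)-4,6-dihydroxy-2-(4-hydroxyphenyl)-1-benzofuran-7-yl]-2-(4-hydroxyphenyl)ethan-1-one | Oc1ccc(CC(=O)c2c(O)cc(O)c3c(C(=O)c4ccc(O)cc4O)c(-c4ccc(O)cc4)oc23)cc1 | intermediate
16 | hexakis-O-(tert-butyldimethylsilyl) ether of 15 | CC(C)(C)[Si](C)(C)Oc1ccc(CC(=O)c2c(O[Si](C)(C)C(C)(C)C)cc(O[Si](C)(C)C(C)(C)C)c3c(C(=O)c4ccc(O[Si](C)(C)C(C)(C)C)cc4O[Si](C)(C)C(C)(C)C)c(-c4ccc(O[Si](C)(C)C(C)(C)C)cc4)oc23)cc1 | intermediate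
17 | 3-(dimethylamino) Mannich base of 16 (racemic, not isolated) | CN(C)CC(c1ccc(O[Si](C)(C)C(C)(C)C)cc1)C(=O)c1c(O[Si](C)(C)C(C)(C)C)cc(O[Si](C)(C)C(C)(C)C)c2c(C(=O)c3ccc(O[Si](C)(C)C(C)(C)C)cc3O[Si](C)(C)C(C)(C)C)c(-c3ccc(O[Si](C)(C)C(C)(C)C)cc3)oc12 | intermediate
18 | hexakis-O-(tert-butyldimethylsilyl) ether of the target | C=C(C(=O)c1c(O[Si](C)(C)C(C)(C)C)cc(O[Si](C)(C)C(C)(C)C)c2c(C(=O)c3ccc(O[Si](C)(C)C(C)(C)C)cc3O[Si](C)(C)C(C)(C)C)c(-c3ccc(O[Si](C)(C)C(C)(C)C)cc3)oc12)c1ccc(O[Si](C)(C)C(C)(C)C)cc1 | intermediate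
19 | 1-[3-(2,4-dihydroxybenzoyl)-4,6-dihydroxy-2-(4-hydroxyphenyl)-1-benzofuran-7-yl]-2-(4-hydroxyphenyl)prop-2-en-1-one (CNP0181958.0) | C=C(C(=O)c1c(O)cc(O)c2c(C(=O)c3ccc(O)cc3O)c(-c3ccc(O)cc3)oc12)c1ccc(O)cc1 | target

**Totals**
Total step count: 12. Longest linear sequence: 11 steps (1 → 2 → 5 → 6 → 8 → 11 → 12 → 14 → 15 → 16 → 18 → 19; step 5 is a one-step side branch).

**Three steps most likely to fail**

Step 3 (oxidative aryl shift). Ring A is electron-rich enough that the trivalent iodine reagent may attack the ring (aryliodonium formation, over-oxidation) instead of the alkene, and the liberated TsOH may strip the MOM group early. The fallback sets out from 5 and comes back at 8. Nucleophilic epoxidation of 5 (H2O2, NaOH, MeOH/CH2Cl2, 0 °C) gives the trans epoxy ketone F1. Brief treatment with BF3·OEt2 (CH2Cl2, −40 °C) opens the epoxide at the benzylic carbon and a 1,2-acyl shift delivers the β-keto aldehyde F2, which has the same skeleton as 6 without the acetal. Exposure of F2 to TsOH·H2O in (CF3)2CHOH, as in step 4, gives 8.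

Step 8 (Friedel–Crafts acylation). SnCl4 chelation at the 3-aroyl ketone can slow the reaction or cleave an ortho methyl ether, the arylacetyl chloride can self-condense, and some C5 or aroyl-ring acylation is possible. The fallback sets out from 12 and comes back at 14. Vilsmeier–Haack reaction (POCl3, DMF, 0 → 60 °C), the most selective electrophile for C7 of 4,6-dimethoxybenzofurans, gives the iminium chloride F3, which aqueous NaOAc hydrolyses to the 7-carbaldehyde F4. Addition of 4-methoxybenzylmagnesium chloride (THF, −78 °C; the hindered diaryl ketone does not react) gives the carbinol F5, and Dess–Martin periodinane oxidation (CH2Cl2, NaHCO3) gives 14.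

Step 12 (final desilylation). Once the C6 hydroxyl is free, any phenoxide can close onto the enone by 6-endo oxa-Michael addition to an isoflavanone-type ring, and the 2-aryl enone can dimerise. The fallback sets out from 16 and comes back at 19, and unveils the alkene last under neutral conditions. C-Methylation of 16 (LiHMDS, MeI, THF, −78 → 0 °C) gives the α-methyl ketone F6. Enolisation and selenenylation (KHMDS, PhSeBr, THF, −78 °C) give the α-methyl-α-phenylselanyl ketone F7. Desilylation (Et3N·3HF, THF) gives the hexaphenol selenide F8, which is stable because it has no enone. Oxidation with H2O2 (THF/H2O, 0 °C) gives the selenoxide F9, whose syn-elimination can only involve the methyl hydrogens and releases 19.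

**Further compounds**
F1 | step 3 | trans-[3-(2,4-dimethoxy-6-(methoxymethoxy)phenyl)oxiran-2-yl](4-methoxyphenyl)methanone (racemic, one enantiomer drawn) | COCOc1cc(OC)cc(OC)c1[C@@H]1O[C@H]1C(=O)c1ccc(OC)cc1
F2 | step 3 | 2-[2,4-dimethoxy-6-(methoxymethoxy)phenyl]-3-(4-methoxyphenyl)-3-oxopropanal (racemic) | COCOc1cc(OC)cc(OC)c1C(C=O)C(=O)c1ccc(OC)cc1
F3 | step 8 | N-{[3-(2,4-dimethoxybenzoyl)-4,6-dimethoxy-2-(4-methoxyphenyl)-1-benzofuran-7-yl]methylidene}-N-methylmethanaminium chloride | C[N+](C)=Cc1c(OC)cc(OC)c2c(C(=O)c3ccc(OC)cc3OC)c(-c3ccc(OC)cc3)oc12.[Cl-]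
F4 | step 8 | 3-(2,4-dimethoxybenzoyl)-4,6-dimethoxy-2-(4-methoxyphenyl)-1-benzofuran-7-carbaldehyde | O=Cc1c(OC)cc(OC)c2c(C(=O)c3ccc(OC)cc3OC)c(-c3ccc(OC)cc3)oc12
F5 | step 8 | 1-[3-(2,4-dimethoxybenzoyl)-4,6-dimethoxy-2-(4-methoxyphenyl)-1-benzofuran-7-yl]-2-(4-methoxyphenyl)ethan-1-ol (racemic) | COc1ccc(CC(O)c2c(OC)cc(OC)c3c(C(=O)c4ccc(OC)cc4OC)c(-c4ccc(OC)cc4)oc23)cc1
F6 | step 12 | α-methyl derivative of 16, the 2-arylpropan-1-one (racemic) | CC(c1ccc(O[Si](C)(C)C(C)(C)C)cc1)C(=O)c1c(O[Si](C)(C)C(C)(C)C)cc(O[Si](C)(C)C(C)(C)C)c2c(C(=O)c3ccc(O[Si](C)(C)C(C)(C)C)cc3O[Si](C)(C)C(C)(C)C)c(-c3ccc(O[Si](C)(C)C(C)(C)C)cc3)oc12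
F7 | step 12 | α-methyl-α-(phenylselanyl) derivative of 16 (racemic) | CC([Se]c1ccccc1)(c1ccc(O[Si](C)(C)C(C)(C)C)cc1)C(=O)c1c(O[Si](C)(C)C(C)(C)C)cc(O[Si](C)(C)C(C)(C)C)c2c(C(=O)c3ccc(O[Si](C)(C)C(C)(C)C)cc3O[Si](C)(C)C(C)(C)C)c(-c3ccc(O[Si](C)(C)C(C)(C)C)cc3)oc12
F8 | step 12 | 1-[3-(2,4-dihydroxybenzoyl)-4,6-dihydroxy-2-(4-hydroxyphenyl)-1-benzofuran-7-yl]-2-(4-hydroxyphenyl)-2-(phenylselanyl)propan-1-one (racemic) | CC([Se]c1ccccc1)(c1ccc(O)cc1)C(=O)c1c(O)cc(O)c2c(C(=O)c3ccc(O)cc3O)c(-c3ccc(O)cc3)oc12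
F9 | step 12 | selenoxide of F8 (diastereomer mixture, not isolated) | CC([Se](=O)c1ccccc1)(c1ccc(O)cc1)C(=O)c1c(O)cc(O)c2c(C(=O)c3ccc(O)cc3O)c(-c3ccc(O)cc3)oc12
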